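A living end dies slowly: at the charges its half-life by the step with transfer agent is 2.7 h, and two of us disputed what that slowness does to these flasks.

in all of them: free monomer 0.050 M; transfer agent 5.00 mM; pre-initiator 0.14 mM
- north: time 6.0 h
- south: time 20 h

    pre-initiator → initiator (k1 = 0.34 /h)
    2 free monomer → homo dimer (k2 = 0.0056 /M/h)
    free monomer + initiator → living end + monomer in chains (k3 = 51 /M/h)
    free monomer + living end → monomer in chains + living end, rate k4*[living end]*[free monomer] (k4 = 910 /M/h)
    living end + transfer agent → dead chain (k5 = 51 /M/h)

- a species is counted by the free monomer in it: one homo dimer counts as two
- two of one species on the left: rate k times its square, two consumed each time
- the average divides the monomer in chains by the number of chains begun, living and dead together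
- run time (north): 6.0 h

1. which of the two ends with the longer chains by the average number of monomer units in a chain (chains begun, living or dead) ("neither" if they lie within 10%) (north / south / neither)
2. average number of monomer units in a chain (chains begun, living or dead) at the end, north
3. average number of monomer units in a chain (chains begun, living or dead) at the end, south

We start from the same division. Monomer joins a living end at 910 /M/h times the free monomer, and the end dies at 51 /M/h times the transfer agent. Dividing one rate by the other removes the living end and time, and at the charges it gives 178. That is ν, the units one living end adds before it dies, the kinetic chain length.

Transfer agent barely moves, since the pre-initiator charge is hardly any of it. But ν falls with free monomer, so with D dead chains and c the free monomer charged, the free monomer left is c·exp(−νD/c). Homo dimer I leave out: per unit of free monomer it goes at 5.60 × 10⁻⁴ /h, far slower than the 0.0637 /h of growth if ends stood at 0.0700 mM.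

The first of us says time has dropped out, so both flasks end alike: with every chain dead, the length is 140, and the answer is neither.

The second, whom I join, says the division doesn't tell how many ends have died yet. The initiator's half-life of 0.27 h is shorter than the pre-initiator's 2.0 h, so I count a chain as begun when the pre-initiator opens. Two first-order clocks then give, for north, 0.122 mM begun and 0.0734 mM dead, so its length is 94.5. For south they give 0.140 mM begun and 0.137 mM dead, so its length is 138.

The forecast takes this side too, with south, 92 (85 to 99) for north and 140 (130 to 150) for south, noting that “the living ends die slowly”.

The simulation gives south, with 91.7 in north and 140 in south, against my 94.5 and 138. The first view has its region in the long run: north reads 142 at 60.0 h and south reads 142 at 200 h, beside its 140. A neighbouring flask is south with 0.020 M of free monomer, so ν is 71.4. νD/c is unchanged, so the same reckoning puts 38.7% of its free monomer into chains and gives a length of 55.3. That flask reads 56.1, with 39.2% of its charged free monomer in chains.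

All constants are made up; no experiment stands behind them.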